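**Plan**

- Retrosynthesis: the C4 ketone is first taken back to a C4 methyl ether (aldehyde oxidation level). Ring C is then cut at O1–C2 and C3–C4 in one retro-hetero-Diels–Alder step, leaving an o-quinone methide built on ring A and 3,4-dimethoxystyrene.
- Enabling feature: O1 and the acyl carbon C4 are ortho substituents of ring A, so O1–C8a=C4a–C4 is a latent 1-oxadiene. C2 carries ring B, whose 4'-methoxy group (para to C2) makes the C2=C3 alkene a polarised, nucleophilic 2π partner.
- Forward: ring A is prepared as the salicylaldehyde (formylation, then one selective O-demethylation of 1,2,3,5-tetramethoxybenzene). Its dimethyl acetal, made in the flask, ionises to the heterodiene, which closes ring C onto the alkene in a single operation. Oxidation at C4 then returns the ketone.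
- Stereochemistry: C2 (S) is set in the cycloaddition by a chiral Brønsted acid (chiral counter-anion control). The C4 centre of the adduct is a temporary stereocentre that the last step erases.

Key step: step 3

Assumption: which enantiomer of the chiral acid delivers the (2S)-adduct cannot be predicted with confidence, so it is chosen by trial. Compounds 1 and 4 are taken as commercially available.

**Route**

Step 1
Reactants: 1 1,2,3,5-tetramethoxybenzene
Product: 2 2,3,4,6-tetramethoxybenzaldehyde
Conditions: POCl3 (1.2 equiv), DMF, 0 °C to 60 °C; then aq. NaOAc
Reagents that add atoms: N,N-dimethylformamide, CN(C)C=O (formyl carbon); water, O (carbonyl oxygen, on work-up)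
Why: Vilsmeier–Haack formylation of a very electron-rich arene whose two free positions are equivalent by symmetry, so a single aldehyde should result.

Step 2
Reactants: 2 2,3,4,6-tetramethoxybenzaldehyde
Product: 3 2-hydroxy-3,4,6-trimethoxybenzaldehyde
Conditions: BCl3 (1.1 equiv), CH2Cl2, −10 °C to rt; then H2O
Reagents that add atoms: none
Why: Chelation-controlled Lewis-acid O-demethylation ortho to a carbonyl group, in which boron bound to the aldehyde oxygen should cleave the C2 methoxy group, because this ether is flanked by the C3 methoxy group, twisted out of conjugation and therefore the more basic of the two ortho ethers, as in the selective cleavage of the flanked ortho methoxy group of 2,3,4,6-tetramethoxyphenyl ketones.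

Step 3
Reactants: 3 2-hydroxy-3,4,6-trimethoxybenzaldehyde; 4 3,4-dimethoxystyrene
Product: 7 (2S,4S)-2-(3,4-dimethoxyphenyl)-4,5,7,8-tetramethoxychromane (2,4-cis), via dimethyl acetal 5 (not isolated), via o-quinone methide 6 (not isolated)
Conditions: HC(OMe)3 (1.1 equiv), 3,3'-bis(2,4,6-triisopropylphenyl)-H8-BINOL N-triflylphosphoramide (5 mol %, its enantiomer chosen for the (2S)-adduct), 5 Å MS, PhMe, rt; then 4 (3 equiv, inhibitor-free), −40 °C to −20 °C; Et3N quench
Reagents that add atoms: trimethyl orthoformate, COC(OC)OC (the C4 methoxy group)
Why: The chiral acid first catalyses acetalisation to 5 and then ionises it, with loss of methanol, to the hydrogen-bonded o-quinone methide/oxocarbenium pair 6, whose O1–C8a=C4a–C4 heterodiene adds across the vinyl group of 4 in an inverse-electron-demand hetero-Diels–Alder reaction in which C3–C4 bonding runs ahead of O1–C2 bonding. The closest known reaction types are the chiral-Brønsted-acid-catalysed [4+2] cycloadditions of o-quinone methides with styrenes and of salicylaldehyde-acetal-derived oxocarbenium ions with vinyl ethers, and the Lewis-acid three-component chromane synthesis from salicylaldehydes, trimethyl orthoformate and styrenes. Ring C closes as a concerted asynchronous [4π+2π] cycloaddition (in the stepwise limit, capture of the C2 benzylic cation by the phenolic O1, 6-exo-trig with respect to the quinoid C2=C1' bond). C2 is controlled by the chiral phosphoramide anion, which holds the heterodiene by hydrogen bonding and ion pairing and leaves one alkene face open, while C4 should follow as cis from the endo transition state of the (E)-methide and is of no consequence because it becomes the carbonyl carbon. Regiochemistry is secured by the 4'-methoxy group para to the vinyl group, which directs the CH2 terminus to C4 and the benzylic carbon to O1. Chemoselectivity over cationic oligomerisation of 4 and over arylation by the free C6 position of ring A is secured by the weak chiral acid, the low temperature, the excess of alkene and the steric shielding of the methide carbon by its two ortho substituents.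

Step 4
Reactants: 7 (2S,4S)-2-(3,4-dimethoxyphenyl)-4,5,7,8-tetramethoxychromane
Product: 8 (2S)-2-(3,4-dimethoxyphenyl)-5,7,8-trimethoxy-2,3-dihydro-4H-chromen-4-one
Conditions: DDQ (1.2 equiv), CH2Cl2/pH 7 phosphate buffer (10:1), 0 °C to rt; filtration through neutral alumina
Reagents that add atoms: water, O (carbonyl oxygen)
Why: DDQ oxidation of an electron-rich benzylic ether (the reaction type behind oxidative p-methoxybenzyl ether cleavage), in which hydride abstraction from C4–H, benzylic to the tetra-oxygenated ring A and α to the methoxy oxygen, should give a methoxy-oxocarbenium ion that water converts into the C4 ketone with loss of methanol, while the neutral, base-free medium leaves the retro-oxa-Michael-prone C2 centre untouched and (S).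

**Compound list**

1 | 1,2,3,5-tetramethoxybenzene | COc1cc(OC)c(OC)c(OC)c1 | starting material
2 | 2,3,4,6-tetramethoxybenzaldehyde | COc1cc(OC)c(C=O)c(OC)c1OC | intermediate
3 | 2-hydroxy-3,4,6-trimethoxybenzaldehyde | COc1cc(OC)c(C=O)c(O)c1OC | intermediate
4 | 3,4-dimethoxystyrene (4-ethenyl-1,2-dimethoxybenzene) | C=Cc1ccc(OC)c(OC)c1 | starting material
5 | 2-(dimethoxymethyl)-3,5,6-trimethoxyphenol (not isolated) | COC(OC)c1c(OC)cc(OC)c(OC)c1O | intermediate
6 | (6E)-2,3,5-trimethoxy-6-(methoxymethylidene)cyclohexa-2,4-dien-1-one (not isolated) | CO/C=C1\C(OC)=CC(OC)=C(OC)C1=O | intermediate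
7 | (2S,4S)-2-(3,4-dimethoxyphenyl)-4,5,7,8-tetramethoxychromane (2,4-cis) | COc1ccc([C@@H]2C[C@H](OC)c3c(OC)cc(OC)c(OC)c3O2)cc1OC | intermediate
8 | (2S)-2-(3,4-dimethoxyphenyl)-5,7,8-trimethoxy-2,3-dihydro-4H-chromen-4-one | COc1ccc([C@@H]2CC(=O)c3c(OC)cc(OC)c(OC)c3O2)cc1OC | target

Total step count: 4. Longest linear sequence: 4 steps (1 → 2 → 3 → 7 → 8).

**Steps most likely to fail**

Step 3. The ion pair may discriminate the two alkene faces poorly. Acid-promoted reopening of the C2–O1 bond may erode the C2 configuration. The cation may also be diverted into oligomerisation of 4, into arylation by the free C6 position of another ring A, or into addition of orthoformate-derived cation to 4. The fallback builds the chromone core first and attaches ring B last by known reactions; it sets out from 1 and returns at 8. Friedel–Crafts acetylation of 1 (AcCl, AlCl3, Et2O), with cleavage of the flanked ortho methoxy group in the same flask, should give 1-(2-hydroxy-3,4,6-trimethoxyphenyl)ethan-1-one F1. Heating with DMF dimethyl acetal (PhMe, 100 °C) should give the enaminone (E)-3-(dimethylamino)-1-(2-hydroxy-3,4,6-trimethoxyphenyl)prop-2-en-1-one F2, which aqueous HCl in CH2Cl2 should close to 5,7,8-trimethoxy-4H-chromen-4-one F3. Asymmetric conjugate addition of 3,4-dimethoxyphenylboronic acid (Pd(OCOCF3)2, 5 mol %; (R)-tert-butyl pyridine-oxazoline ligand or its enantiomer, whichever delivers 2S; NH4PF6, H2O, ClCH2CH2Cl, 60 °C) then forms the C2–C1' bond and gives 8 under base-free conditions.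

Step 4. Hydride abstraction may take place at the C2–H bond, which is also a benzylic ether position, and open ring C. The flavanone may be dehydrogenated further across C2–C3, or ring A, with its para-disposed C5 and C8 methoxy groups, may suffer oxidative demethylation. The fallback separates solvolysis from oxidation, sets out from 7 and returns at 8. Solvolysis of the C4 ether at high dilution (PPTS, THF/H2O, rt) should give (2S)-2-(3,4-dimethoxyphenyl)-5,7,8-trimethoxychroman-4-ol F4 as a mixture of C4 epimers. Oxidation of the alcohol with Dess–Martin periodinane (NaHCO3, CH2Cl2, 0 °C) should then give 8 without touching C2.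

Step 2. Regiocontrol of the deprotection may be lost, by cleavage of the unflanked C6 methoxy group or of both ortho ethers. The fallback turns the selective cleavage into a selective alkylation, sets out from 2 and returns at 3. Deliberate cleavage of both ortho ethers (BCl3, 3 equiv, CH2Cl2, rt) should give 2,6-dihydroxy-3,4-dimethoxybenzaldehyde F5. Mono-methylation (MeI, 1.0 equiv, K2CO3, acetone, rt) should then take place at the unflanked, less hindered C6 hydroxyl and give 3.

**Further compounds**

F1 | step 3 | 1-(2-hydroxy-3,4,6-trimethoxyphenyl)ethan-1-one | CC(=O)c1c(O)c(OC)c(OC)cc1OC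
F2 | step 3 | (E)-3-(dimethylamino)-1-(2-hydroxy-3,4,6-trimethoxyphenyl)prop-2-en-1-one | CN(C)/C=C/C(=O)c1c(O)c(OC)c(OC)cc1OC
F3 | step 3 | 5,7,8-trimethoxy-4H-chromen-4-one | O=c1ccoc2c1c(OC)cc(OC)c2OC
F4 | step 4 | (2S)-2-(3,4-dimethoxyphenyl)-5,7,8-trimethoxychroman-4-ol (C4 epimers) | COc1ccc([C@@H]2CC(O)c3c(OC)cc(OC)c(OC)c3O2)cc1OC
F5 | step 2 | 2,6-dihydroxy-3,4-dimethoxybenzaldehyde | COc1cc(O)c(C=O)c(O)c1OC
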